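The vessel is closed, stirred and held at one temperature, and every reading is of Sbt.

| flask | Sbt | Ptn | Ctl | Pdt | time |
|---|---|---|---|---|---|
| gamma | 0.250 M | 0.275 M | 0.0250 M |  |  |
| eta | 0.150 M | 0.175 M | 0.0250 M |  |  |
| delta | 0.250 M | 0.550 M | 0.0250 M |  |  |
| epsilon | 0.250 M | 0.275 M | 0.0250 M | 0.120 M |  |
| theta | 0.0830 M | 0.275 M | 0.0130 M |  | 5.4 h |

| run | time / h | [Sbt] / M |
|---|---|---|
| gamma run | 0.68 | 0.0819 |
| gamma run | 1.4 | 0.0454 |
| gamma run | 2.0 | 0.0322 |
| gamma run | 2.7 | 0.0252 |
| gamma run | 3.4 | 0.0197 |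
| gamma run | 4.0 | 0.0171 |
| gamma run | 4.7 | 0.0155 |
| gamma run | 5.4 | 0.0128 |
| eta run | 0.68 | 0.0667 |
| eta run | 1.4 | 0.0414 |
| eta run | 2.0 | 0.0322 |
| eta run | 2.7 | 0.0253 |
| eta run | 3.4 | 0.0200 |
| eta run | 4.0 | 0.0159 |
| eta run | 4.7 | 0.0156 |
| eta run | 5.4 | 0.0128 |
| delta run | 0.68 | 0.0695 |
| delta run | 1.4 | 0.0373 |
| delta run | 2.0 | 0.0249 |
| delta run | 2.7 | 0.0168 |
| delta run | 3.4 | 0.0146 |
| delta run | 4.0 | 0.0111 |
| delta run | 4.7 | 0.0090 |
| delta run | 5.4 | 0.0106 |
| epsilon run | 0.68 | 0.0821 |
| epsilon run | 1.4 | 0.0457 |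
| epsilon run | 2.0 | 0.0321 |
| epsilon run | 2.7 | 0.0243 |
| epsilon run | 3.4 | 0.0205 |
| epsilon run | 4.0 | 0.0166 |
| epsilon run | 4.7 | 0.0150 |
| epsilon run | 5.4 | 0.0125 |

(standard deviation of a reading: 8 × 10⁻⁴ M)

- Overall: Sbt + Ptn -> Pdt, with Ctl as catalyst.
- Constant volume, constant temperature.
- An order is taken over about fifteen percent of the charge, up and down.

1. the power of [Ptn] that the first rate follows, about the charge of the gamma run; measure it at two percent of Sbt made into Pdt
2. the power of [Sbt] that the first rate follows, about the charge of the gamma run; measure it at two percent of Sbt made into Pdt (one fixed amount of Pdt, the same in the runs compared)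
3. Sbt in the theta run at 5.4 h, as a share of the Sbt charged

The chair asked that each reading be written as f, the fraction of the charged Sbt still present. She also asked for N, the inverse of f minus one.

A first member took the gamma flask, where Sbt is the limiting reagent. She reported that N goes from 2.05 at 0.68 h to 18.5 at 5.4 h. In powers of ten, log N against log t has slope 1.06. She took this as the mark of a loss second order in Sbt. She proposed the loss constant b, which is N divided by the charge and by the time, and read 13.7 M⁻¹ h⁻¹ from the gamma flask. Then f is the inverse of one plus b times charge times time.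

A second member tried b on the eta flask, with its smaller charge of Sbt. It predicts f of 8.25 % at 5.4 h, and he read 8.53 %.

A third member took the delta flask, with twice the Ptn of gamma. Its first reading gives N of 2.60 against 2.05. If the catalysed part follows the first power of Ptn, then 73.2 % of the gamma N carries no Ptn. She argued that the small Ptn effect on the delta readings can therefore hide a large one on the first rate. She added that the delta b goes from 15.3 M⁻¹ h⁻¹ early to 22.8 M⁻¹ h⁻¹ at 4.7 h, and she took this to mean that the catalysed part is first order in Sbt, not second. The meeting committed to orders near one for both Ptn and Sbt.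

For the theta flask the chair reckoned N as 6.15, hence f of 14.0 %. She noted that theta holds about half the Ctl of gamma, so this b may run high there.

The forecast, made apart, parts from this on the orders, giving 0.12 for Ptn and 1.4 for Sbt with 18 % for theta, on the ground that “Ptn dependence is therefore weak”.

The flask gives 1.2 for Ptn, 1.0 for Sbt and 15.1 % for theta.

    2 Ctl ⇌ Ctl2, settled at all times (268.0 M⁻¹)
    Ctl2 + Sbt + Ptn → Pdt + Ctl2 (145.1 M⁻² h⁻¹)
    2 Ctl → 2 E (125.3 M⁻¹ h⁻¹)
    2 Sbt → L (4.896 M⁻¹ h⁻¹)

From that share, the theta flask has its own b of 12.5 M⁻¹ h⁻¹, against 13.7 M⁻¹ h⁻¹ from gamma. The main reason for the low theta share is the passing of 2 Sbt into L. The theta run without that step keeps 66.9 % of its Sbt instead of 15.1 %, and its b drops to 1.10 M⁻¹ h⁻¹.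

The data were computed for an exercise; the scatter is artificial.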